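The 20-membered macrocycle is opened at the N–CH2 bond between the secondary amine of the spermidine bridge and its four-carbon chain. That nitrogen, the only basic one, is carried as an acidic 2-nitrobenzenesulfonamide, the CH2 as a primary chloride. The two chains hang on the cis-fused hexahydrodibenzofuran core as Z-acrylamide arms at the quaternary carbon C9b and at aryl carbon C8. The key step, an intramolecular sulfonamide N-alkylation, closes the macrocycle in one operation; it exploits the two Z-alkenes and the folded tricycle as turn elements. The core comes from desymmetrisation of a 4-aryl-4-cyanocyclohexadienone and oxa-Michael ring closure.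

Key step: step 14

Remarks on the chemistry:
- Core positions follow dibenzofuran numbering: cyclohexane ring C1–C4, ring-fusion carbons C4a (O-bearing) and C9b (quaternary), ether oxygen O5, aryl ring C5a–C9a. The target is then (3R,4aR,9bS), with the 3-OH cis to the C4a–O bond.
- Compounds 1, 14 and 23 are taken as commercially available.
- In step 4 the ligand hand is the one expected to give the R enone; if the sense of induction is the opposite one, its antipode is used.

Step 1
Reactants: 1 2-(5-bromo-2-methoxyphenyl)acetonitrile; 2 methyl acrylate (2.1 equiv)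
Product: 4 methyl 5-(5-bromo-2-methoxyphenyl)-5-cyano-2-oxocyclohexane-1-carboxylate (racemic keto/enol mixture), via open-chain diester 3 (not isolated)
Conditions: KOt-Bu (2.2 equiv), THF, 0 °C → rt; aq HCl
Reagents that add atoms: none
Why: Double Michael addition of the benzylic nitrile anion to two acrylates, followed in the same pot by Dieckmann condensation, builds the quaternary carbon and the six-membered ring; the stereocentres formed are erased in step 2.

Step 2
Reactants: 4 methyl 5-(5-bromo-2-methoxyphenyl)-5-cyano-2-oxocyclohexane-1-carboxylate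
Product: 5 1-(5-bromo-2-methoxyphenyl)-4-oxocyclohexane-1-carbonitrile (achiral)
Conditions: LiCl (2 equiv), H2O (2 equiv), DMSO, 150 °C
Reagents that add atoms: none
Why: Krapcho dealkoxycarbonylation of the β-keto ester leaves the hindered tertiary nitrile and the aryl bromide untouched.

Step 3
Reactants: 5 1-(5-bromo-2-methoxyphenyl)-4-oxocyclohexane-1-carbonitrile
Product: 6 1-(5-bromo-2-methoxyphenyl)-4-oxocyclohexa-2,5-diene-1-carbonitrile (achiral, prochiral at C1)
Conditions: IBX (4 equiv), DMSO, 80 °C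
Reagents that add atoms: none
Why: IBX α,β-dehydrogenation on both sides of the ketone gives the cross-conjugated dienone, which cannot aromatise because C4 of the dienone is quaternary.

Step 4
Reactants: 6 1-(5-bromo-2-methoxyphenyl)-4-oxocyclohexa-2,5-diene-1-carbonitrile
Product: 8 (R)-1-(5-bromo-2-methoxyphenyl)-4-oxocyclohex-2-ene-1-carbonitrile, via silyl dienol ether 7 (not isolated)
Conditions: Cu(OAc)2 (5 mol %), (R)-DTBM-SEGPHOS (5.5 mol %), (EtO)2MeSiH (1.1 equiv), toluene, −20 °C; then 1 M HCl, THF, 0 °C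
Reagents that add atoms: none
Why: CuH-catalysed asymmetric conjugate reduction desymmetrises the dienone, the chiral bisphosphine–copper hydride choosing one of the two enantiotopic enone arms and so fixing the quaternary carbon as R, while the silyl dienol ether shields the product from a second reduction until the acidic work-up.

Step 5
Reactants: 8 (R)-1-(5-bromo-2-methoxyphenyl)-4-oxocyclohex-2-ene-1-carbonitrile
Product: 10 (4aR,9bR)-8-bromo-3-oxo-1,2,3,4,4a,9b-hexahydrodibenzo[b,d]furan-9b-carbonitrile, via free phenol 9 (not isolated)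
Conditions: BBr3 (2.5 equiv), CH2Cl2, −78 → 0 °C; aq NaHCO3; then Et3N (0.2 equiv), CH2Cl2, rt
Reagents that add atoms: none
Why: Aryl methyl ether cleavage frees the phenol, which closes the furan ring by 5-exo-trig oxa-Michael addition to the enone (faster than addition to the nitrile); the short tether allows only cis fusion, so C9b dictates C4a.

Step 6
Reactants: 10 (4aR,9bR)-8-bromo-3-oxo-1,2,3,4,4a,9b-hexahydrodibenzo[b,d]furan-9b-carbonitrile
Product: 11 (3R,4aR,9bR)-8-bromo-3-hydroxy-1,2,3,4,4a,9b-hexahydrodibenzo[b,d]furan-9b-carbonitrile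
Conditions: LiBH(s-Bu)3 (1.2 equiv), THF, −78 °C; aq NH4Cl
Reagents that add atoms: none
Why: Bulky trialkylborohydride reduction, in which the chair with the small nitrile axial and the C4a–O bond axial should take the hydride equatorially, away from that 1,3-diaxial oxygen, to give the axial 3-OH cis to the ring-fusion oxygen.

Step 7
Reactants: 11 (3R,4aR,9bR)-8-bromo-3-hydroxy-1,2,3,4,4a,9b-hexahydrodibenzo[b,d]furan-9b-carbonitrile
Product: 13 (3R,4aR,9bS)-8-bromo-3-hydroxy-1,2,3,4,4a,9b-hexahydrodibenzo[b,d]furan-9b-carbaldehyde, via N-aluminated aldimine 12 (not isolated)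
Conditions: i-Bu2AlH (3 equiv), CH2Cl2, −78 → 0 °C; then 1 M HCl, 0 °C
Reagents that add atoms: water, O
Why: Partial reduction of the hindered tertiary nitrile stops at the N-aluminated aldimine, which is hydrolysed on acidic work-up to the non-enolisable aldehyde; the free hydroxyl only consumes one hydride equivalent.

Step 8
Reactants: 14 4-chlorobutan-1-amine hydrochloride; 15 bromoacetyl bromide
Product: 16 2-bromo-N-(4-chlorobutyl)acetamide
Conditions: K2CO3, CH2Cl2/H2O, 0 °C
Reagents that add atoms: none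
Why: Schotten–Baumann N-acylation is much faster than displacement at either carbon–halogen bond or cyclisation of the free amine.

Step 9
Reactants: 16 2-bromo-N-(4-chlorobutyl)acetamide; 17 diphenyl phosphite
Product: 18 diphenyl {2-[(4-chlorobutyl)amino]-2-oxoethyl}phosphonate
Conditions: i-Pr2NEt (1.2 equiv), CH2Cl2, 0 °C → rt; aq NaHCO3
Reagents that add atoms: none
Why: Michaelis–Becker reaction, in which the phosphite anion displaces the activated α-bromide selectively over the unactivated primary chloride.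

Step 10
Reactants: 13 (3R,4aR,9bS)-8-bromo-3-hydroxy-1,2,3,4,4a,9b-hexahydrodibenzo[b,d]furan-9b-carbaldehyde; 18 diphenyl {2-[(4-chlorobutyl)amino]-2-oxoethyl}phosphonate (1.2 equiv)
Product: 19 (2Z)-3-[(3R,4aR,9bS)-8-bromo-3-hydroxy-1,2,3,4,4a,9b-hexahydrodibenzo[b,d]furan-9b-yl]-N-(4-chlorobutyl)prop-2-enamide
Conditions: KOt-Bu (1.15 equiv), THF, −78 °C; then 13, −78 → 0 °C; aq NH4Cl
Reagents that add atoms: none
Why: Z-selective Horner–Wadsworth–Emmons olefination with a diaryl phosphonoacetamide, whose fast oxaphosphetane collapse preserves the kinetic cis adduct, a preference reinforced by the α-quaternary aldehyde.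

Step 11
Reactants: 20 propane-1,3-diamine (5 equiv); 21 2-nitrobenzenesulfonyl chloride
Product: 22 N-(3-aminopropyl)-2-nitrobenzenesulfonamide
Conditions: CH2Cl2, 0 °C; aq Na2CO3
Reagents that add atoms: none
Why: Monosulfonylation of the diamine, made selective by the large excess of diamine.

Step 12
Reactants: 22 N-(3-aminopropyl)-2-nitrobenzenesulfonamide; 23 (Z)-3-iodoprop-2-enoic acid
Product: 24 (2Z)-3-iodo-N-{3-[(2-nitrophenyl)sulfonylamino]propyl}prop-2-enamide
Conditions: EDC·HCl (1.2 equiv), HOBt, CH2Cl2, 0 °C → rt, dark; aq NaHCO3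
Reagents that add atoms: none
Why: Carbodiimide amide coupling at low temperature without nucleophilic catalyst keeps the Z-iodoalkene geometry, and the sulfonamide N–H is not acylated.

Step 13
Reactants: 19 (2Z)-3-[(3R,4aR,9bS)-8-bromo-3-hydroxy-1,2,3,4,4a,9b-hexahydrodibenzo[b,d]furan-9b-yl]-N-(4-chlorobutyl)prop-2-enamide; 25 bis(pinacolato)diboron (1.1 equiv); 24 (2Z)-3-iodo-N-{3-[(2-nitrophenyl)sulfonylamino]propyl}prop-2-enamide (1.2 equiv)
Product: 27 (2Z)-N-(4-chlorobutyl)-3-[(3R,4aR,9bS)-3-hydroxy-8-{(1Z)-3-[(3-{[(2-nitrophenyl)sulfonyl]amino}propyl)amino]-3-oxoprop-1-en-1-yl}-1,2,3,4,4a,9b-hexahydrodibenzo[b,d]furan-9b-yl]prop-2-enamide, via aryl pinacol boronate 26 (not isolated)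
Conditions: Pd(dppf)Cl2 (5 mol %), KOAc (3 equiv), 1,4-dioxane, 85 °C; then 24, aq K3PO4 (3 equiv), rt, dark
Reagents that add atoms: none
Why: One-pot Miyaura borylation and Suzuki–Miyaura coupling, in which oxidative addition of the Z-alkenyl iodide and reductive elimination proceed with retention to give the Z-cinnamamide, while the alkyl chloride and the sulfonamide stay inert at room temperature.

Step 14
Reactants: 27 (2Z)-N-(4-chlorobutyl)-3-[(3R,4aR,9bS)-3-hydroxy-8-{(1Z)-3-[(3-{[(2-nitrophenyl)sulfonyl]amino}propyl)amino]-3-oxoprop-1-en-1-yl}-1,2,3,4,4a,9b-hexahydrodibenzo[b,d]furan-9b-yl]prop-2-enamide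
Product: 29 N-(2-nitrophenylsulfonyl) macrocycle (target 30 carrying the sulfonyl group on the amine nitrogen between the propylene and butylene chains), via primary iodide 28 (not isolated)
Conditions: Cs2CO3 (3 equiv), NaI (2 equiv), DMF, 60 °C, 1 mM (27 added over 12 h)
Reagents that add atoms: none
Why: Cs2CO3 deprotonates only the 2-nitrobenzenesulfonamide N–H (far more acidic than the two amide N–H and the secondary O–H), iodide turns the primary chloride into the iodide in situ (Finkelstein), and the sulfonamide anion displaces iodide by SN2 to form the bond between the propylene-bearing nitrogen and the terminal CH2 of the butylene chain. The closest known reaction type is the Fukuyama alkylation of 2-nitrobenzenesulfonamides with alkyl halides, which is established for medium and large polyamine rings under high dilution. The ring closed is the 20-membered ring, in a 20-exo-tet mode. No stereocentre is formed or touched, and both Z-alkenes are spectators because carbonate neither adds to nor deprotonates secondary acrylamides. The step needs N-alkylation at the sulfonamide over self-alkylation of the neighbouring amide and over oligomerisation; the pKa gap, high dilution and the convergent orientation of the C8 and C9b arms imposed by the two Z-alkenes and the cis-fused tricycle should secure this.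

Step 15
Reactants: 29 N-(2-nitrophenylsulfonyl) macrocycle
Product: 30 target macrocycle (3R,4aR,9bS; both alkenes Z; free secondary amine)
Conditions: PhSH (1.5 equiv), K2CO3 (3 equiv), MeCN, rt, dark
Reagents that add atoms: none
Why: Fukuyama denosylation, in which thiolate ipso-attack on the 2-nitroaryl ring (Meisenheimer complex) and loss of SO2 release the secondary amine; secondary acrylamides are poor thiol acceptors, so the Z-alkenes should persist.

Compound list
1 | 2-(5-bromo-2-methoxyphenyl)acetonitrile | N#CCc1cc(Br)ccc1OC | starting material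
2 | methyl acrylate | C=CC(=O)OC | starting material
3 | dimethyl 4-(5-bromo-2-methoxyphenyl)-4-cyanoheptanedioate | COC(=O)CCC(C#N)(CCC(=O)OC)c1cc(Br)ccc1OC | intermediate
4 | methyl 5-(5-bromo-2-methoxyphenyl)-5-cyano-2-oxocyclohexane-1-carboxylate (racemic) | COC(=O)C1CC(C#N)(c2cc(Br)ccc2OC)CCC1=O | intermediate
5 | 1-(5-bromo-2-methoxyphenyl)-4-oxocyclohexane-1-carbonitrile | N#CC1(c2cc(Br)ccc2OC)CCC(=O)CC1 | intermediate
6 | 1-(5-bromo-2-methoxyphenyl)-4-oxocyclohexa-2,5-diene-1-carbonitrile | N#CC1(c2cc(Br)ccc2OC)C=CC(=O)C=C1 | intermediate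
7 | (R)-1-(5-bromo-2-methoxyphenyl)-4-{[diethoxy(methyl)silyl]oxy}cyclohexa-2,4-diene-1-carbonitrile | N#C[C@@]1(c2cc(Br)ccc2OC)C=CC(O[Si](C)(OCC)OCC)=CC1 | intermediate
8 | (R)-1-(5-bromo-2-methoxyphenyl)-4-oxocyclohex-2-ene-1-carbonitrile | N#C[C@@]1(c2cc(Br)ccc2OC)C=CC(=O)CC1 | intermediate
9 | (R)-1-(5-bromo-2-hydroxyphenyl)-4-oxocyclohex-2-ene-1-carbonitrile | N#C[C@@]1(c2cc(Br)ccc2O)C=CC(=O)CC1 | intermediate
10 | (4aR,9bR)-8-bromo-3-oxo-1,2,3,4,4a,9b-hexahydrodibenzo[b,d]furan-9b-carbonitrile (cis-fused) | N#C[C@]23CCC(=O)C[C@H]2Oc2ccc(Br)cc23 | intermediate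
11 | (3R,4aR,9bR)-8-bromo-3-hydroxy-1,2,3,4,4a,9b-hexahydrodibenzo[b,d]furan-9b-carbonitrile (3-OH cis to C4a–O) | N#C[C@]23CC[C@@H](O)C[C@H]2Oc2ccc(Br)cc23 | intermediate
12 | (3R,4aR,9bR)-8-bromo-9b-(iminomethyl)-1,2,3,4,4a,9b-hexahydrodibenzo[b,d]furan-3-ol (present as its N-aluminium derivative) | N=C[C@]23CC[C@@H](O)C[C@H]2Oc2ccc(Br)cc23 | intermediate
13 | (3R,4aR,9bS)-8-bromo-3-hydroxy-1,2,3,4,4a,9b-hexahydrodibenzo[b,d]furan-9b-carbaldehyde | O=C[C@]23CC[C@@H](O)C[C@H]2Oc2ccc(Br)cc23 | intermediate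
14 | 4-chlorobutan-1-amine hydrochloride | Cl.NCCCCCl | starting material
15 | bromoacetyl bromide | BrCC(Br)=O | starting material
16 | 2-bromo-N-(4-chlorobutyl)acetamide | O=C(CBr)NCCCCCl | intermediate
17 | diphenyl phosphite | O=[PH](Oc1ccccc1)Oc1ccccc1 | starting material
18 | diphenyl {2-[(4-chlorobutyl)amino]-2-oxoethyl}phosphonate | O=C(CP(=O)(Oc1ccccc1)Oc1ccccc1)NCCCCCl | intermediate
19 | (2Z)-3-[(3R,4aR,9bS)-8-bromo-3-hydroxy-1,2,3,4,4a,9b-hexahydrodibenzo[b,d]furan-9b-yl]-N-(4-chlorobutyl)prop-2-enamide | O=C(NCCCCCl)/C=C\[C@]23CC[C@@H](O)C[C@H]2Oc2ccc(Br)cc23 | intermediate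
20 | propane-1,3-diamine | NCCCN | starting material
21 | 2-nitrobenzenesulfonyl chloride | O=[N+]([O-])c1ccccc1S(Cl)(=O)=O | starting material
22 | N-(3-aminopropyl)-2-nitrobenzenesulfonamide | NCCCNS(=O)(=O)c1ccccc1[N+](=O)[O-] | intermediate
23 | (Z)-3-iodoprop-2-enoic acid | OC(=O)/C=C\I | starting material
24 | (2Z)-3-iodo-N-{3-[(2-nitrophenyl)sulfonylamino]propyl}prop-2-enamide | O=C(/C=C\I)NCCCNS(=O)(=O)c1ccccc1[N+](=O)[O-] | intermediate
25 | bis(pinacolato)diboron | CC1(C)OB(OC1(C)C)B1OC(C)(C)C(C)(C)O1 | starting material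
26 | (2Z)-N-(4-chlorobutyl)-3-[(3R,4aR,9bS)-3-hydroxy-8-(4,4,5,5-tetramethyl-1,3,2-dioxaborolan-2-yl)-1,2,3,4,4a,9b-hexahydrodibenzo[b,d]furan-9b-yl]prop-2-enamide | O=C(NCCCCCl)/C=C\[C@]23CC[C@@H](O)C[C@H]2Oc2ccc(B4OC(C)(C)C(C)(C)O4)cc23 | intermediate
27 | (2Z)-N-(4-chlorobutyl)-3-[(3R,4aR,9bS)-3-hydroxy-8-{(1Z)-3-[(3-{[(2-nitrophenyl)sulfonyl]amino}propyl)amino]-3-oxoprop-1-en-1-yl}-1,2,3,4,4a,9b-hexahydrodibenzo[b,d]furan-9b-yl]prop-2-enamide | O=C(NCCCCCl)/C=C\[C@]23CC[C@@H](O)C[C@H]2Oc2ccc(cc23)/C=C\C(=O)NCCCNS(=O)(=O)c2ccccc2[N+](=O)[O-] | intermediate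
28 | N-(4-iodobutyl) analogue of 27 (same configuration, both alkenes Z) | O=C(NCCCCI)/C=C\[C@]23CC[C@@H](O)C[C@H]2Oc2ccc(cc23)/C=C\C(=O)NCCCNS(=O)(=O)c2ccccc2[N+](=O)[O-] | intermediate
29 | N-(2-nitrophenylsulfonyl) macrocycle: 20-membered ring in which the (3R,4aR,9bS)-3-hydroxyhexahydrodibenzofuran is bridged from C9b to C8 by (Z)-CH=CH–C(O)NH–(CH2)4–N(SO2C6H4-2-NO2)–(CH2)3–NHC(O)–(Z)-CH=CH | O=C1/C=C\[C@]23CC[C@@H](O)C[C@H]2Oc2ccc(cc23)/C=C\C(=O)NCCCN(CCCCN1)S(=O)(=O)c1ccccc1[N+](=O)[O-] | intermediate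
30 | target: the same 20-membered macrocycle with a free secondary amine, (3R,4aR,9bS), 3-OH cis to the C4a–O bond, both alkenes Z | O=C1/C=C\[C@]23CC[C@@H](O)C[C@H]2Oc2ccc(cc23)/C=C\C(=O)NCCCNCCCCN1 | target

Total step count: 15. Longest linear sequence: 11 steps (steps 1–7, 10, 13, 14, 15).

Steps most likely to fail

1. Step 14. Chain growth between two molecules may outrun the ring closure, or the amide next to the butylene chain may alkylate itself (five-membered ring) once the iodide has formed. The fallback sets out from 13 and comes back at 29; it closes the same N–CH2 bond by an intramolecular Fukuyama–Mitsunobu reaction of an alcohol under neutral redox conditions, with no halide and no carbonate base. Commercial 4-aminobutan-1-ol is N-acylated with 15 (K2CO3, CH2Cl2/H2O, 0 °C) to 2-bromo-N-(4-hydroxybutyl)acetamide F1. Michaelis–Becker reaction with 17 (i-Pr2NEt, CH2Cl2) should give diphenyl {2-[(4-hydroxybutyl)amino]-2-oxoethyl}phosphonate F2. Z-selective Horner–Wadsworth–Emmons olefination of 13 with F2 (KOt-Bu, THF, −78 → 0 °C) should give the N-(4-hydroxybutyl) Z-acrylamide F3. Miyaura borylation to the aryl pinacol boronate F4, used in the same pot, and Suzuki–Miyaura coupling with 24 should give the seco alcohol F5. PPh3 and DIAD in toluene/THF at high dilution should then alkylate the sulfonamide with the primary alcohol, the hindered axial secondary hydroxyl reacting more slowly, and give 29.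

2. Step 13. The Z geometry may be lost by isomerisation of the alkenyl–palladium intermediate or of the product, and the electron-rich aryl boronate may protodeboronate before it couples. The fallback sets out from 19 and comes back at 27; it sets the second Z-alkene by kinetically controlled olefination instead of cross-coupling. Reductive carbonylation of 19 (Pd(OAc)2, dppb, N-formylsaccharin, Et3SiH, Na2CO3, DMF, 80 °C) should give the 8-formyl compound F6. In parallel 22 is N-acylated with 15 to 2-bromo-N-{3-[(2-nitrophenyl)sulfonylamino]propyl}acetamide F7, which with 17 and i-Pr2NEt should give the diphenyl phosphonate F8. Z-selective Horner–Wadsworth–Emmons olefination of F6 with the dianion of F8 (KOt-Bu, 2 equiv, THF, −78 → 0 °C) should give 27.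

3. Step 4. Reduction may run on to the achiral saturated ketone, and discrimination between the two enantiotopic enone arms may be insufficient. The fallback sets out from 5 and comes back at 8; it desymmetrises the saturated ketone instead of the dienone. Enantioselective deprotonation of 5 with lithium bis[(R)-1-phenylethyl]amide (or its antipode, whichever leads to the R series) in the presence of Me3SiCl (THF, −100 °C) should give (R)-1-(5-bromo-2-methoxyphenyl)-4-[(trimethylsilyl)oxy]cyclohex-3-ene-1-carbonitrile F9. Saegusa–Ito oxidation (Pd(OAc)2, MeCN, rt) should then give 8.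

Further compounds
F1 | step 14 | 2-bromo-N-(4-hydroxybutyl)acetamide | O=C(CBr)NCCCCO
F2 | step 14 | diphenyl {2-[(4-hydroxybutyl)amino]-2-oxoethyl}phosphonate | O=C(CP(=O)(Oc1ccccc1)Oc1ccccc1)NCCCCO
F3 | step 14 | (2Z)-3-[(3R,4aR,9bS)-8-bromo-3-hydroxy-1,2,3,4,4a,9b-hexahydrodibenzo[b,d]furan-9b-yl]-N-(4-hydroxybutyl)prop-2-enamide | O=C(NCCCCO)/C=C\[C@]23CC[C@@H](O)C[C@H]2Oc2ccc(Br)cc23
F4 | step 14 | (2Z)-N-(4-hydroxybutyl)-3-[(3R,4aR,9bS)-3-hydroxy-8-(4,4,5,5-tetramethyl-1,3,2-dioxaborolan-2-yl)-1,2,3,4,4a,9b-hexahydrodibenzo[b,d]furan-9b-yl]prop-2-enamide | O=C(NCCCCO)/C=C\[C@]23CC[C@@H](O)C[C@H]2Oc2ccc(B4OC(C)(C)C(C)(C)O4)cc23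
F5 | step 14 | (2Z)-N-(4-hydroxybutyl)-3-[(3R,4aR,9bS)-3-hydroxy-8-{(1Z)-3-[(3-{[(2-nitrophenyl)sulfonyl]amino}propyl)amino]-3-oxoprop-1-en-1-yl}-1,2,3,4,4a,9b-hexahydrodibenzo[b,d]furan-9b-yl]prop-2-enamide | O=C(NCCCCO)/C=C\[C@]23CC[C@@H](O)C[C@H]2Oc2ccc(cc23)/C=C\C(=O)NCCCNS(=O)(=O)c2ccccc2[N+](=O)[O-]
F6 | step 13 | (2Z)-N-(4-chlorobutyl)-3-[(3R,4aR,9bS)-8-formyl-3-hydroxy-1,2,3,4,4a,9b-hexahydrodibenzo[b,d]furan-9b-yl]prop-2-enamide | O=C(NCCCCCl)/C=C\[C@]23CC[C@@H](O)C[C@H]2Oc2ccc(C=O)cc23
F7 | step 13 | 2-bromo-N-{3-[(2-nitrophenyl)sulfonylamino]propyl}acetamide | O=C(CBr)NCCCNS(=O)(=O)c1ccccc1[N+](=O)[O-]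
F8 | step 13 | diphenyl [2-({3-[(2-nitrophenyl)sulfonylamino]propyl}amino)-2-oxoethyl]phosphonate | O=C(CP(=O)(Oc1ccccc1)Oc1ccccc1)NCCCNS(=O)(=O)c1ccccc1[N+](=O)[O-]
F9 | step 4 | (R)-1-(5-bromo-2-methoxyphenyl)-4-[(trimethylsilyl)oxy]cyclohex-3-ene-1-carbonitrile | N#C[C@@]1(c2cc(Br)ccc2OC)CC=C(O[Si](C)(C)C)CC1
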